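## Retrosynthetic overview
1. The last operations are removal of two aryl silyl ethers and a Suzuki coupling that attaches the (E)-3-hydroxypropenyl chain at C7–Br.
2. The C3–CH2OH group comes from a C3-vinyl group by oxidative cleavage and reduction, done before the cinnamyl alkene exists.
3. Rings A and B are bought. The dioxane ring is the only ring formed, closed last at O1–C8a by copper-catalysed O-arylation with retention, so the cis ring needs an anti (erythro) alcohol.
4. Key C2–C3 bond: the ring-A aldehyde carbon is joined to the oxygen-bearing carbon of an (E)-γ-aryloxyallylboronate that already carries ring B on its oxygen. That carbon is a masked acrolein carbonyl carbon acting as a nucleophile (d1 + a1). A chiral phosphoric acid sets both stereocentres in this step.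
5. The boronate comes from an iodophenol and (E)-3-chloropropenyl-Bpin by ether formation, followed by iridium-catalysed alkene transposition in the flask.

Assumption: the SMILES is read as the cis isomer, (2S,3R), with the locants O1–C2(aryl)–C3(side arm)–O4, OMe on C5 and the para substituent on C7, and these locants are kept for all benzodioxanes below; (R)-TRIP is taken to direct attack to the re face of ArCHO as it does for allyl- and crotyl-Bpin, and (S)-TRIP is used if the first run shows the opposite sense.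

## Route

Step 1
Reactants: 1 3,4-dihydroxy-5-methoxybenzaldehyde (5-hydroxyvanillin)
Product: 2 3-methoxy-4,5-bis(triisopropylsilyloxy)benzaldehyde
Conditions: TIPSCl (2.5 equiv), imidazole (5 equiv), DMAP (cat.), DMF, 40 °C
Reagents that add atoms: chlorotriisopropylsilane (TIPSCl), CC(C)[Si](Cl)(C(C)C)C(C)C
Why: Imidazole-promoted silyl ether protection of both phenols, with TIPS chosen because aryl TIPS ethers survive Cs2CO3 at 80 °C and aqueous K3PO4 yet fall to buffered fluoride at 0 °C.

Step 2
Reactants: 3 4-bromo-2-methoxyphenol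
Product: 4 4-bromo-2-iodo-6-methoxyphenol
Conditions: NaI (1.05 equiv), aq NaOCl (1.05 equiv, slow addition), MeOH, 0 °C
Reagents that add atoms: sodium iodide, [Na+].[I-]
Why: Electrophilic aromatic iodination in which NaOI made in situ iodinates the phenoxide ortho to O− (para is blocked by Br and OMe is the weaker director), giving the I/Br pair needed for two successive halogen-selective couplings.

Step 3
Reactants: 4 4-bromo-2-iodo-6-methoxyphenol; 5 (E)-3-chloroprop-1-enylboronic acid pinacol ester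
Product: 6 2-[(E)-3-(4-bromo-2-iodo-6-methoxyphenoxy)prop-1-enyl]-4,4,5,5-tetramethyl-1,3,2-dioxaborolane
Conditions: K2CO3 (1.5 equiv), DMF, 60 °C
Reagents that add atoms: none
Why: Williamson ether synthesis (SN2 at the primary allylic chloride) by the acidic phenoxide, in which the alkenyl–Bpin unit is inert to dry K2CO3 and keeps its E geometry.

Step 4 (key step)
Reactants: 6 alkenylboronate ether; 2 3-methoxy-4,5-bis(triisopropylsilyloxy)benzaldehyde
Product: 9 (1S,2R)-2-(4-bromo-2-iodo-6-methoxyphenoxy)-1-[3-methoxy-4,5-bis(triisopropylsilyloxy)phenyl]but-3-en-1-ol (anti adduct), via (E)-gamma-aryloxyallyl pinacolboronate 7 (not isolated), via adduct O-boronate 8 (not isolated)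
Conditions: [Ir(cod)(PPh2Me)2]PF6 (3 mol %, H2-activated then Ar-purged), ClCH2CH2Cl, rt, 1 h; then 2, (R)-TRIP (10 mol %), 4 Å MS, 0 °C to rt, 24 h; aq NaHCO3
Reagents that add atoms: none
Why: Proposed new method: the H2-activated cationic iridium hydride moves the C=C of 6 by one position (insertion/β-hydride elimination, the catalyst type that turns allyl ethers into (E)-propenyl ethers and 3-silyloxy-1-alkenylboronates into (E)-γ-silyloxyallylboronates) to give (E)-7, whose oxygen-bearing carbon, formally the carbonyl carbon of acrolein now acting as a d1 nucleophile, attacks the carbonyl carbon of 2 through a closed six-membered Zimmerman–Traxler allylboration transition state, so that E geometry gives the anti relationship while (R)-TRIP, hydrogen-bonded to a boronate oxygen and the formyl C–H, exposes the re face and fixes 1S and hence 2R; the closest known reactions are the chiral-phosphoric-acid-catalysed anti-alkoxyallylboration of aldehydes with (E)-γ-alkoxyallyl pinacolboronates and the tandem iridium/phosphoric acid alkenylboronate transposition–allylation, the new element being an O-aryl group that is the whole of ring B.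

Step 5
Reactants: 9 anti adduct
Product: 10 (2S,3R)-7-bromo-3-ethenyl-5-methoxy-2-[3-methoxy-4,5-bis(triisopropylsilyloxy)phenyl]-2,3-dihydro-1,4-benzodioxine (cis)
Conditions: CuI (10 mol %), 3,4,7,8-tetramethyl-1,10-phenanthroline (20 mol %), Cs2CO3 (1.5 equiv), toluene (0.02 M), 80 °C, Ar
Reagents that add atoms: none
Why: Intramolecular Ullmann-type C–O coupling in which the monovalent copper alkoxide reacts with the neighbouring C–I bond (ArI reacts far faster than ArBr at 80 °C) without touching either C(sp3)–O bond, so both centres are retained and the anti alcohol becomes the cis-(2S,3R) ring, while copper avoids the 5-exo Heck cyclisation that palladium would trigger in an o-iodoaryl allyl ether.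

Step 6
Reactants: 10 cis vinyl benzodioxane
Product: 12 cis-(2S,3R)-7-bromo-3-(hydroxymethyl)-5-methoxy-2-[3-methoxy-4,5-bis(triisopropylsilyloxy)phenyl]-2,3-dihydro-1,4-benzodioxine, via cis C3-carbaldehyde 11 (not isolated)
Conditions: O3, pyridine (3 equiv), CH2Cl2, −78 °C (Sudan Red 7B end point); then NaBH4, MeOH, −78 to 0 °C
Reagents that add atoms: ozone, [O-][O+]=O
Why: Ozonolysis in the presence of pyridine (direct, peroxide-free delivery of the aldehyde) followed by in situ borohydride reduction cuts the only alkene down to CH2OH, and reducing the α-aryloxy aldehyde 11 below 0 °C before any work-up keeps C3 from epimerising to the trans series.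

Step 7
Reactants: 12 cis bromo alcohol; 13 (E)-3-hydroxyprop-1-enylboronic acid pinacol ester
Product: 14 cis-(2S,3R)-3-(hydroxymethyl)-7-[(E)-3-hydroxyprop-1-enyl]-5-methoxy-2-[3-methoxy-4,5-bis(triisopropylsilyloxy)phenyl]-2,3-dihydro-1,4-benzodioxine
Conditions: Pd(OAc)2 (3 mol %), SPhos (6 mol %), K3PO4 (2 equiv), THF/H2O 10:1, 50 °C
Reagents that add atoms: none
Why: Suzuki–Miyaura coupling at the remaining C–Br bond transfers the alkenyl group with retention of E geometry, and the free hydroxyls, the aryl TIPS ethers and both stereocentres (no free para-phenol, hence no quinone methide path) tolerate aqueous K3PO4 at 50 °C.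

Step 8
Reactants: 14 bis-TIPS ether of the target
Product: 15 5-[(2S,3R)-3-(hydroxymethyl)-7-[(E)-3-hydroxyprop-1-enyl]-5-methoxy-2,3-dihydro-1,4-benzodioxin-2-yl]-3-methoxybenzene-1,2-diol (CNP0174261.1)
Conditions: TBAF (2.2 equiv), AcOH (2.5 equiv), THF, 0 °C, 20 min, Ar; pH 6 buffer
Reagents that add atoms: none
Why: Fluoride-induced desilylation of the two aryl silyl ethers is fast at 0 °C, and the acetic acid buffer keeps the liberated para-phenol protonated so that the benzylic C2–O1 bond cannot open to a quinone methide and drift to the trans isomer.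

## Compound list
1 | 3,4-dihydroxy-5-methoxybenzaldehyde | COc1cc(C=O)cc(O)c1O | starting material
2 | 3-methoxy-4,5-bis(triisopropylsilyloxy)benzaldehyde | COc1cc(C=O)cc(O[Si](C(C)C)(C(C)C)C(C)C)c1O[Si](C(C)C)(C(C)C)C(C)C | intermediate
3 | 4-bromo-2-methoxyphenol | COc1cc(Br)ccc1O | starting material
4 | 4-bromo-2-iodo-6-methoxyphenol | COc1cc(Br)cc(I)c1O | intermediate
5 | (E)-3-chloroprop-1-enylboronic acid pinacol ester | ClC/C=C/B1OC(C)(C)C(C)(C)O1 | starting material
6 | 2-[(E)-3-(4-bromo-2-iodo-6-methoxyphenoxy)prop-1-enyl]-4,4,5,5-tetramethyl-1,3,2-dioxaborolane | COc1cc(Br)cc(I)c1OC/C=C/B1OC(C)(C)C(C)(C)O1 | intermediate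
7 | 2-[(E)-3-(4-bromo-2-iodo-6-methoxyphenoxy)prop-2-enyl]-4,4,5,5-tetramethyl-1,3,2-dioxaborolane (not isolated) | COc1cc(Br)cc(I)c1O/C=C/CB1OC(C)(C)C(C)(C)O1 | intermediate
8 | O-(pinacolatoboryl) derivative of 9, (1S,2R) (not isolated) | COc1cc([C@H](OB2OC(C)(C)C(C)(C)O2)[C@@H](C=C)Oc2c(I)cc(Br)cc2OC)cc(O[Si](C(C)C)(C(C)C)C(C)C)c1O[Si](C(C)C)(C(C)C)C(C)C | intermediate
9 | (1S,2R)-2-(4-bromo-2-iodo-6-methoxyphenoxy)-1-[3-methoxy-4,5-bis(triisopropylsilyloxy)phenyl]but-3-en-1-ol | COc1cc([C@H](O)[C@@H](C=C)Oc2c(I)cc(Br)cc2OC)cc(O[Si](C(C)C)(C(C)C)C(C)C)c1O[Si](C(C)C)(C(C)C)C(C)C | intermediate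
10 | (2S,3R)-7-bromo-3-ethenyl-5-methoxy-2-[3-methoxy-4,5-bis(triisopropylsilyloxy)phenyl]-2,3-dihydro-1,4-benzodioxine (cis) | COc1cc([C@@H]2Oc3cc(Br)cc(OC)c3O[C@@H]2C=C)cc(O[Si](C(C)C)(C(C)C)C(C)C)c1O[Si](C(C)C)(C(C)C)C(C)C | intermediate
11 | cis C3-carbaldehyde, same spatial arrangement as 10 (the CIP label of the CHO-bearing carbon reads S only because CHO outranks C2) (not isolated) | COc1cc([C@@H]2Oc3cc(Br)cc(OC)c3O[C@@H]2C=O)cc(O[Si](C(C)C)(C(C)C)C(C)C)c1O[Si](C(C)C)(C(C)C)C(C)C | intermediate
12 | cis-(2S,3R)-7-bromo-3-(hydroxymethyl)-5-methoxy-2-[3-methoxy-4,5-bis(triisopropylsilyloxy)phenyl]-2,3-dihydro-1,4-benzodioxine | COc1cc([C@@H]2Oc3cc(Br)cc(OC)c3O[C@@H]2CO)cc(O[Si](C(C)C)(C(C)C)C(C)C)c1O[Si](C(C)C)(C(C)C)C(C)C | intermediate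
13 | (E)-3-hydroxyprop-1-enylboronic acid pinacol ester | OC/C=C/B1OC(C)(C)C(C)(C)O1 | starting material
14 | bis-TIPS ether of the target, cis-(2S,3R) | COc1cc([C@@H]2Oc3cc(/C=C/CO)cc(OC)c3O[C@@H]2CO)cc(O[Si](C(C)C)(C(C)C)C(C)C)c1O[Si](C(C)C)(C(C)C)C(C)C | intermediate
15 | 5-[(2S,3R)-3-(hydroxymethyl)-7-[(E)-3-hydroxyprop-1-enyl]-5-methoxy-2,3-dihydro-1,4-benzodioxin-2-yl]-3-methoxybenzene-1,2-diol | COc1cc([C@@H]2Oc3cc(/C=C/CO)cc(OC)c3O[C@@H]2CO)cc(O)c1O | target

## Step count and risks
Total step count: 8.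
Longest linear sequence: 7 (3 → 4 → 6 → 9 → 10 → 12 → 14 → 15).

**Step 4.**
- Risk: the bulky, weakly nucleophilic γ-aryloxyallyl-Bpin may react slowly, or the face selectivity with an O-aryl group may be poor.
- Fallback, from 6 and 2 back to 9: give up catalyst control of the face and keep only the E → anti transfer.
- 7 is generated as before and heated with 2 without the acid (toluene, 50 °C). The chair transition state gives 8 together with its mirror image, the (1R,2S)-O-boronate F1.
- Hydrolysis gives the racemic anti alcohol, that is 9 plus the (1R,2S)-alcohol F2.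
- Acylative kinetic resolution ((S)-benzotetramisole 5 mol %, propionic anhydride 0.6 equiv, iPr2NEt, CHCl3, 0 °C) turns F2 into the (1R,2S)-propionate F3. This leaves 9, which is separated on silica.

**Step 5.**
- Risk: the hindered secondary alkoxide must form a cis ring, and it could instead expel the good aryloxide leaving group from the allylic C3 to give a vinyl epoxide.
- Fallback, from 9 back to 12: remove the alkene first, so that C3 is no longer allylic and palladium can be used without a Heck pathway.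
- Ozonolysis of 9 (O3, pyridine, CH2Cl2, −78 °C) gives the (2S,3S)-β-hydroxy aldehyde F4. This is reduced in the same flask (NaBH4, MeOH) to the (1S,2R)-1,3-diol F5.
- TBSCl/imidazole (CH2Cl2, 0 °C) silylates only the primary hydroxyl and gives the mono-TBS ether F6.
- Pd(OAc)2, 2-(di-tert-butylphosphino)-1,1'-binaphthyl and Cs2CO3 (toluene, 65 °C) close the ring at the C–I bond, again with retention, to the cis TBS ether F7.
- Camphorsulfonic acid in MeOH (0 °C) removes the alkyl TBS group but not the aryl TIPS groups and gives 12.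

**Step 6.**
- Risk: ozone may attack the two trioxygenated arenes, and 11 can epimerise.
- Fallback, from 10 back to 11: replace ozone by a stepwise osmium/periodate sequence.
- OsO4 (2 mol %) and N-methylmorpholine N-oxide in acetone/H2O give the vicinal diol F8 (both epimers at the new carbinol carbon).
- NaIO4 in THF/pH 7 buffer (0 °C) cleaves F8 to 11. This is reduced at once with NaBH4 as in step 6 to give 12.

## Further compounds
F1 | step 4 | (1R,2S)-O-(pinacolatoboryl) adduct, mirror image of 8 | COc1cc([C@@H](OB2OC(C)(C)C(C)(C)O2)[C@H](C=C)Oc2c(I)cc(Br)cc2OC)cc(O[Si](C(C)C)(C(C)C)C(C)C)c1O[Si](C(C)C)(C(C)C)C(C)C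
F2 | step 4 | (1R,2S)-2-(4-bromo-2-iodo-6-methoxyphenoxy)-1-[3-methoxy-4,5-bis(triisopropylsilyloxy)phenyl]but-3-en-1-ol, mirror image of 9 | COc1cc([C@@H](O)[C@H](C=C)Oc2c(I)cc(Br)cc2OC)cc(O[Si](C(C)C)(C(C)C)C(C)C)c1O[Si](C(C)C)(C(C)C)C(C)C
F3 | step 4 | (1R,2S)-propionate of F2 | COc1cc([C@@H](OC(=O)CC)[C@H](C=C)Oc2c(I)cc(Br)cc2OC)cc(O[Si](C(C)C)(C(C)C)C(C)C)c1O[Si](C(C)C)(C(C)C)C(C)C
F4 | step 5 | (2S,3S)-2-(4-bromo-2-iodo-6-methoxyphenoxy)-3-hydroxy-3-[3-methoxy-4,5-bis(triisopropylsilyloxy)phenyl]propanal | COc1cc([C@H](O)[C@@H](C=O)Oc2c(I)cc(Br)cc2OC)cc(O[Si](C(C)C)(C(C)C)C(C)C)c1O[Si](C(C)C)(C(C)C)C(C)C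
F5 | step 5 | (1S,2R)-2-(4-bromo-2-iodo-6-methoxyphenoxy)-1-[3-methoxy-4,5-bis(triisopropylsilyloxy)phenyl]propane-1,3-diol | COc1cc([C@H](O)[C@@H](CO)Oc2c(I)cc(Br)cc2OC)cc(O[Si](C(C)C)(C(C)C)C(C)C)c1O[Si](C(C)C)(C(C)C)C(C)C
F6 | step 5 | (1S,2R)-2-(4-bromo-2-iodo-6-methoxyphenoxy)-3-(tert-butyldimethylsilyloxy)-1-[3-methoxy-4,5-bis(triisopropylsilyloxy)phenyl]propan-1-ol | COc1cc([C@H](O)[C@@H](CO[Si](C)(C)C(C)(C)C)Oc2c(I)cc(Br)cc2OC)cc(O[Si](C(C)C)(C(C)C)C(C)C)c1O[Si](C(C)C)(C(C)C)C(C)C
F7 | step 5 | O-TBS ether of 12, cis-(2S,3R) | COc1cc([C@@H]2Oc3cc(Br)cc(OC)c3O[C@@H]2CO[Si](C)(C)C(C)(C)C)cc(O[Si](C(C)C)(C(C)C)C(C)C)c1O[Si](C(C)C)(C(C)C)C(C)C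
F8 | step 6 | 1-[cis-7-bromo-5-methoxy-2-[3-methoxy-4,5-bis(triisopropylsilyloxy)phenyl]-2,3-dihydro-1,4-benzodioxin-3-yl]ethane-1,2-diol (ring centres as in 10, epimers at the new carbinol carbon) | COc1cc([C@@H]2Oc3cc(Br)cc(OC)c3O[C@@H]2C(O)CO)cc(O[Si](C(C)C)(C(C)C)C(C)C)c1O[Si](C(C)C)(C(C)C)C(C)C
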